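**Overview**

Cuts: first the two C–H bonds at C3 and C4 (flavan back to flav-3-ene). Next the C2–C1' bond between the pyran ring and the trimethoxyphenyl ring B (back to a racemic 2-ethoxy-2H-chromene and an arylboronic acid). Last, O1–C2 and C3=C4 of the derived coumarin (back to a salicylaldehyde and a two-carbon ylide).
Feature: C2 is bonded to O1 and, with C3=C4 in place, ends an O1–C2–C3–C4 oxa-allyl unit fused to ring A. Loss of a leaving group from C2 gives a flat, aromatic 1-benzopyrylium ion stabilised by O1 and by the 7-OMe group (para to C4a), so C2 can be flattened and rebuilt in the step that attaches ring B.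
Forward: ring A is bought. The pyran ring closes at the coumarin stage (Wittig for C3=C4, lactonisation for O1–C2), ring B is joined at C2, and the C3=C4 alkene is saturated last.
Stereo: the single centre C2 comes from catalyst control alone. A tartrate-derived (TADDOL) phosphonite on nickel steers both acetal enantiomers to (S). The hydrogenation leaves C2 untouched and the descriptor unchanged (O1 > C1' > C3 > H before and after).

Key step: step 5

Assumption: the sense of induction of the phosphonite cannot be predicted safely for this donor-rich substrate pair, so L* stands for whichever tartrate-derived antipode a trial run (chiral HPLC, chiroptical correlation of the flavan) shows to give (S); both antipodes are equally accessible.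

**Route**

Step 1
Reactants: 1 2,3,4-trimethoxybenzaldehyde
Product: 3 2-hydroxy-3,4-dimethoxybenzaldehyde, via boron chelate 2 (not isolated)
Conditions: BCl3 (1.1 equiv), CH2Cl2, −10 °C to rt; then H2O
Reagents that add atoms: none
Why: Chelation-directed Lewis-acid ether cleavage, in which boron is held between the formyl oxygen and the ortho methoxy oxygen so that chloride removes only that methyl group to give chelate 2, which water hydrolyses, while the 3- and 4-OMe groups have no chelating partner and should stay.

Step 2
Reactants: 3 2-hydroxy-3,4-dimethoxybenzaldehyde; 4 ethyl (triphenylphosphoranylidene)acetate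
Product: 7 7,8-dimethoxycoumarin, via E-cinnamate 5 (not isolated), via Z-cinnamate 6 (not isolated)
Conditions: 4 (1.2 equiv), PhNEt2, reflux (ca. 215 °C), N2
Reagents that add atoms: ethyl (triphenylphosphoranylidene)acetate (4), CCOC(=O)C=P(c1ccccc1)(c1ccccc1)c1ccccc1
Why: Wittig olefination with a stabilised ylide gives mainly 5, which equilibrates with 6 at this temperature, and since only 6 can lactonise through its ortho phenol with loss of ethanol the mixture should drain to the coumarin, a standard one-pot Wittig/lactonisation of salicylaldehydes.

Step 3
Reactants: 7 7,8-dimethoxycoumarin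
Product: 9 rac-7,8-dimethoxy-2H-chromen-2-ol, via aluminium lactolate 8 (not isolated)
Conditions: DIBAL-H (1.1 equiv), CH2Cl2, −78 °C; then aq. Rochelle salt, to rt; used crude
Reagents that add atoms: none
Why: Partial lactone reduction with DIBAL-H, in which one hydride adds 1,2 to the carbonyl and the tetrahedral lactolate 8 should persist at −78 °C until hydrolysis, so reduction stops at the lactol, whose racemic C2 is of no consequence.

Step 4
Reactants: 9 rac-7,8-dimethoxy-2H-chromen-2-ol
Product: 10 rac-2-ethoxy-7,8-dimethoxy-2H-chromene
Conditions: EtOH, PPTS (5 mol %), 4 Å MS, rt; Et3N quench; Et3N-deactivated silica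
Reagents that add atoms: ethanol, CCO
Why: Acid-catalysed acetalisation of a lactol (Fischer-glycosidation type), easy here because C2 is both O1-bearing and allylic, driven by ethanol as solvent and by the sieves, and mild enough to leave the alkene and the aryl ethers alone.

Step 5
Reactants: 10 rac-2-ethoxy-7,8-dimethoxy-2H-chromene; 11 3,4,5-trimethoxyphenylboronic acid
Product: 13 (2S)-7,8-dimethoxy-2-(3,4,5-trimethoxyphenyl)-2H-chromene, via nickel-bound chromenylium borate 12 (not isolated)
Conditions: Ni(cod)2 (10 mol %), L* (TADDOL-derived P-phenyl phosphonite, 12 mol %), 11 (2 equiv), 1,4-dioxane, rt to 40 °C, no base, Ar, dark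
Reagents that add atoms: 3,4,5-trimethoxyphenylboronic acid (11), COc1cc(B(O)O)cc(OC)c1OC
Why: Boronic acid 11 serves as a mild Lewis acid at the ethoxy oxygen, so that Ni(0)L* can break the allylic C2–OEt bond of either enantiomer of 10 and give 12, the aromatic 7,8-dimethoxychromenylium ion held on nickel as an η3 C2–C3–C4 oxa-allyl, its counter-ion being the ethoxyborate formed from 11. That borate hands its trimethoxyphenyl group to nickel without added base, and reductive elimination then makes the C2–C1' bond and frees Ni(0). The closest known reaction type is the base-free nickel-catalysed Suzuki–Miyaura arylation of 2-alkoxy-2H-chromenes by C(sp3)–O activation, also known in an enantioselective form using TADDOL-derived phosphonites, so only the donor-rich substrate pair is new. No ring closes in this step, so no mode of closure has to be assigned. C2 is the only new stereocentre and is set by the chiral phosphonite: the cation is planar and nickel can change faces by way of the free ion, so the acetal configuration is forgotten and the ligand alone decides on which face aryl transfer and C–C bond formation occur (enantioconvergence, not resolution). Besides face selectivity the step needs C2 over C4 regioselectivity, which the substrate supplies because coupling at the O1-bearing terminus keeps C3=C4 conjugated with ring A whereas coupling at C4 would leave an isolated enol ether, and the aryl–OMe bonds are inert to this catalyst at the temperature used.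

Step 6
Reactants: 13 (2S)-7,8-dimethoxy-2-(3,4,5-trimethoxyphenyl)-2H-chromene
Product: 14 (2S)-7,8,3',4',5'-pentamethoxyflavan [(2S)-7,8-dimethoxy-2-(3,4,5-trimethoxyphenyl)chromane]
Conditions: H2 (1 atm), RhCl(PPh3)3 (5 mol %), PhMe/EtOH 1:1, rt, dark, directly after step 5
Reagents that add atoms: none
Why: Homogeneous hydrogenation with Wilkinson's catalyst adds H2 to the unhindered cis-disubstituted C3=C4 alkene and, unlike palladium on carbon, has little tendency to hydrogenolyse the benzylic and allylic C2–O1 bond, and since C2 takes no part the S configuration should be carried over.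

**Compound list**

1 | 2,3,4-trimethoxybenzaldehyde | COc1ccc(C=O)c(OC)c1OC | starting material
2 | dichloro(6-formyl-2,3-dimethoxyphenoxy)borane, boron also held by the formyl oxygen | COc1ccc(C=O)c(OB(Cl)Cl)c1OC | intermediate
3 | 2-hydroxy-3,4-dimethoxybenzaldehyde | COc1ccc(C=O)c(O)c1OC | intermediate
4 | ethyl (triphenylphosphoranylidene)acetate | CCOC(=O)C=P(c1ccccc1)(c1ccccc1)c1ccccc1 | starting material
5 | ethyl (E)-3-(2-hydroxy-3,4-dimethoxyphenyl)prop-2-enoate | CCOC(=O)/C=C/c1ccc(OC)c(OC)c1O | intermediate
6 | ethyl (Z)-3-(2-hydroxy-3,4-dimethoxyphenyl)prop-2-enoate | CCOC(=O)/C=C\c1ccc(OC)c(OC)c1O | intermediate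
7 | 7,8-dimethoxycoumarin (7,8-dimethoxy-2H-chromen-2-one) | COc1ccc2ccc(=O)oc2c1OC | intermediate
8 | diisobutylaluminium 7,8-dimethoxy-2H-chromen-2-olate (racemic) | COc1ccc2C=CC(O[Al](CC(C)C)CC(C)C)Oc2c1OC | intermediate
9 | rac-7,8-dimethoxy-2H-chromen-2-ol | COc1ccc2C=CC(O)Oc2c1OC | intermediate
10 | rac-2-ethoxy-7,8-dimethoxy-2H-chromene | CCOC1C=Cc2ccc(OC)c(OC)c2O1 | intermediate
11 | 3,4,5-trimethoxyphenylboronic acid | COc1cc(B(O)O)cc(OC)c1OC | starting material
12 | 7,8-dimethoxychromenylium ethoxy(dihydroxy)(3,4,5-trimethoxyphenyl)borate, cation bound η3 (C2–C3–C4) to Ni(L*); nickel fragment left out of the SMILES | COc1ccc2ccc[o+]c2c1OC.CCO[B-](O)(O)c1cc(OC)c(OC)c(OC)c1 | intermediate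
13 | (2S)-7,8-dimethoxy-2-(3,4,5-trimethoxyphenyl)-2H-chromene | COc1cc([C@@H]2C=Cc3ccc(OC)c(OC)c3O2)cc(OC)c1OC | intermediate
14 | (2S)-7,8,3',4',5'-pentamethoxyflavan | COc1cc([C@@H]2CCc3ccc(OC)c(OC)c3O2)cc(OC)c1OC | target

**Count**

Total steps: 6. Longest linear sequence: 6 steps (1 to 14); 4 and 11 are bought and enter directly.

**Steps most likely to fail**

Step 5. Cleavage of the C2–OEt bond may be slow, because the donor-stabilised cation is a weak electrophile for nickel and the 8-OMe group crowds O1. The ligand may also discriminate poorly between the two faces for this substrate pair. The fallback gives up the cross-coupling and sets C2 by reagent-controlled ketone reduction followed by an invertive ring closure.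
- It sets out from 3. Claisen–Schmidt condensation with commercial 3',4',5'-trimethoxyacetophenone (KOH, EtOH) should give (E)-3-(2-hydroxy-3,4-dimethoxyphenyl)-1-(3,4,5-trimethoxyphenyl)prop-2-en-1-one F1.
- Hydrogenation of the enone alkene (H2, Pd/C, EtOAc) should give 3-(2-hydroxy-3,4-dimethoxyphenyl)-1-(3,4,5-trimethoxyphenyl)propan-1-one F2.
- Noyori transfer hydrogenation with RuCl[(R,R)-TsDPEN](p-cymene) in HCO2H/Et3N should give 6-[(3R)-3-hydroxy-3-(3,4,5-trimethoxyphenyl)propyl]-2,3-dimethoxyphenol F3.
- An intramolecular Mitsunobu etherification (PPh3, DIAD, THF, 0 °C) closes O1–C2 with inversion, R to S with the priority order unchanged, and comes back to the route at 14.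

Step 3. The tetrahedral aluminate may collapse with expulsion of the phenoxide and take up a second hydride (over-reduction). The lactol may also open during work-up, and the open enal may isomerise from Z to E. The fallback avoids the lactone oxidation level altogether.
- It sets out from 3. The Schweizer reaction with vinyltriphenylphosphonium bromide (NaH, DMF, heat), an oxa-Michael addition of the phenoxide followed by an intramolecular Wittig reaction, should give 7,8-dimethoxy-2H-chromene F4.
- Hydride abstraction from C2 with DDQ (1.0 equiv) in CH2Cl2/EtOH produces the chromenylium ion. Ethanol captures it at C2, which comes back to the route at 10.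

Step 6. A rhodium hydride may move the alkene towards C2 and so erode the stereocentre. The allylic and benzylic C2–O1 bond may be cleaved, or a slow hydrogenation may leave time for racemisation by reversible oxa-6π ring opening. The fallback replaces metal catalysis by a metal-free, concerted transfer of two hydrogens from diimide. Diimide is generated at rt from 2-nitrobenzenesulfonyl hydrazide and Et3N in CH2Cl2 in the dark, and it has no pathway for alkene migration or C–O cleavage. The fallback sets out from 13 and comes back at 14, and no new compound arises on this way (F0).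

**Further compounds**

F1 | step 5 | (E)-3-(2-hydroxy-3,4-dimethoxyphenyl)-1-(3,4,5-trimethoxyphenyl)prop-2-en-1-one | COc1cc(C(=O)/C=C/c2ccc(OC)c(OC)c2O)cc(OC)c1OC
F2 | step 5 | 3-(2-hydroxy-3,4-dimethoxyphenyl)-1-(3,4,5-trimethoxyphenyl)propan-1-one | COc1cc(C(=O)CCc2ccc(OC)c(OC)c2O)cc(OC)c1OC
F3 | step 5 | 6-[(3R)-3-hydroxy-3-(3,4,5-trimethoxyphenyl)propyl]-2,3-dimethoxyphenol | COc1cc([C@H](O)CCc2ccc(OC)c(OC)c2O)cc(OC)c1OC
F4 | step 3 | 7,8-dimethoxy-2H-chromene | COc1ccc2C=CCOc2c1OC
F0 | step 6 | none | none
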